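**Numbering used throughout** (TBS = tert-butyldimethylsilyl; flavan numbering O1, C2, C3, C4, C4a, C5–C8, C8a for all chromane intermediates): 1 daphnetin; 2 its bis-TBS ether; 3 lactol; 4 ethyl chromene acetal; 5 arylboronic acid; 6 diethyl arylboronate; 7 (2S)-flav-3-ene; 8 trans-bromohydrin; 9 epoxide cis to the aryl group; 10 hydroxy acetate; 11 dimer mono-acetate; 12 hexasilylated dimer diol; 13 target.

## Analysis of the target

CNP0266687.1 (C30H26O11) is an ether-linked dimer of two 7,8,4'-trihydroxyflavan-3,4-diol units, each built from a pyrogallol-type ring A fused to the dihydropyran ring C (O1, C2, C3, C4, C4a, C8a), with a 4-hydroxyphenyl ring B on C2. The units are joined by a single ether oxygen: it is O3 of one unit (the lower unit, which keeps a free C4 hydroxyl) and it sits on C4 of the other (the upper unit, which keeps a free C3 hydroxyl). All six stereocentres lie in the two rings C and both units have the same configuration, (2R,3R,4S): the 2-aryl group and O3 are cis, O3 and O4 are trans, so that with the aryl group equatorial the C3–O and C4–O bonds are trans-diaxial. Read along the two rings C, the atoms H–O3–C3–C4 (upper unit)–O3–C3–C4–OH (lower unit) are the regioregular head-to-tail dimer of a 3,4-epoxide capped by one molecule of water; this hidden repeat is the feature on which the route is built. Both C4–O bonds are benzylic to a ring A whose O1 is ortho and whose O7 is para to C4a, so they ionise under acid, are cleaved by hydrogenolysis and, once O7 is a free phenol, can leave through a quinone methide under base; the 7,8-catechols oxidise readily. The difficulties are the 2,3-cis relationship (electrophiles add to a flav-3-ene anti to the aryl group), joining two identical halves only through O3 of one and C4 of the other without chain growth, and unmasking eight hydroxyls without acid, strong base or hydrogen.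

## Retrosynthetic reasoning

**13 ⇒ 12 ⇒ 11 (no skeletal bond cut).** The six phenols are masked as aryl TBS ethers and O4 of the lower unit as an acetate. Silyl ethers are chosen because fluoride removes them without touching the two benzylic C4–O bonds, which rules out benzyl, methyl and acetal protection. The acetate is removed first by hydride, while all phenols are still silylated, so that no para-phenoxide can expel it.

**11 ⇒ 9 + 9 (both C4–O bonds cut in one operation).** The C4–O3 ether bond of the upper unit and the C4–OAc bond of the lower unit are cut together. Each is benzylic and trans to the neighbouring O3, which is the retron of an epoxide opened at C4 with inversion. Cutting here turns the unsymmetrical dimer into two molecules of one compound, epoxide 9, plus one carboxylic acid. The forward reaction must open the first molecule of 9 with the acid (giving 10), let O3 of 10 open the second molecule at C4, and stop there.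

**9 ⇒ 8 ⇒ 7 (C3–O and C4–O bonds).** The oxirane of 9 lies on the face of the 2-aryl group, which direct epoxidation of 7 cannot reach. It is therefore traced to bromohydrin 8: bromine adds to C3 anti to the aryl group, oxygen to C4 on the aryl face, and ring closure by that oxygen inverts C3. All of C3 and C4 in both halves of 13 is thus relayed from C2 of 7.

**7 ⇒ 4 + 5 (C2–aryl bond).** C2 is the only stereocentre that needs an external source of chirality. Cutting the C2–aryl bond leads to the benzopyrylium ion latent in acetal 4 and the aryl nucleophile 5; the forward step is a catalytic enantioselective boronate addition that gives the 2H-chromene directly, with the C3=C4 alkene already in place.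

**4 ⇒ 2 ⇒ 1 (oxidation level only).** Acetal 4 is the reduced and acetalised form of coumarin 2, the silyl ether of commercial daphnetin 1, which already contains ring A with the 7,8-oxygenation and all carbons of ring C.

## Alternatives that were turned down

**Alternative 1:** The textbook route cuts the same C4–O3 ether bond but between two separately prepared, differently protected flavans: the electrophile A1 (a tri-O-benzyl 4β-benzylsulfanyl flavan-3-ol) and the nucleophile A2 (its 4β-allyloxy analogue). The forward key step is AgBF4-promoted ionisation of the C4–S bond of A1 in the presence of A2. It was turned down on three grounds: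
- A1 and A2 each need their own sequence of asymmetric alkene dihydroxylation, ring closure, an oxidation/reduction detour at C3 to reach 2,3-cis, and a separate benzylic oxidation at C4. That is roughly twice the number of operations, and the identity of the two halves goes unused.
- A1 carries a free O3 and can attack its own cation, so A2 must be used in excess.
- The benzyl ethers would have to be removed by hydrogenolysis next to two benzylic C4–O bonds.

**Alternative 2:** The ether oxygen could be introduced as an ester, and ring C of the lower unit built around it. The upper-unit alcohol A3 would be acylated with the α-aryl-α-aryloxyacetic acid A4 to give ester A5. Olefinic-ester cyclisation (TiCl4, TMEDA, Zn, PbCl2, CH3CHBr2) would close ring C as the cyclic enol ether A6 (new C3=C4 bond), and hydroboration/oxidation anti to the 2-aryl group would set C3 and C4 of the lower unit together. The stereochemical logic is sound, but it was turned down: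
- The future C2 in A4 and A5 is benzylic, O-substituted and α to a carbonyl, so it epimerises during acylation of a hindered benzylic alcohol and under the titanium/amine conditions.
- A3 must still be made by another route.
- About eight more steps are needed, with risk in at least four of them rather than in one.

**Alternative 3:** Ring C of the upper unit could be built in a three-component inverse-demand hetero-Diels–Alder reaction. Aldehyde A7, alcohol 10 and the (Z)-enol acetate A8 would be combined under acid to give cycloadduct A9, forming C4–O, C3–C4 and O1–C2 at once. It was turned down because none of the three new stereocentres is secured: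
- The endo preference of such cycloadditions places the 2-aryl and 4-alkoxy groups cis, whereas the target needs them trans.
- A stepwise path through a 4-silyloxybenzyl cation would lose the cis geometry of A8 and hence the 2,3-cis relationship.
- The only chiral element is the remote alkoxy group from 10, which gives no facial control.
- The regiochemistry relies on the aryl group outweighing the acyloxy group as donor.

Key step: step 6

Remark on the chemistry: α denotes the face of ring C that carries the 2-aryl group and β the opposite face; CIP descriptors change along the route where substituent priorities change, not the spatial arrangement.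

## Route

Step 1
Reactants: 1 daphnetin (7,8-dihydroxy-2H-chromen-2-one)
Product: 2 7,8-bis(TBSO)-2H-chromen-2-one
Conditions: TBSCl (2.4 equiv), imidazole (5 equiv), DMF, rt
Reagents that add atoms: tert-butyldimethylsilyl chloride, CC(C)(C)[Si](C)(C)Cl
Why: Imidazole-mediated silylation of both catechol hydroxyls; aryl silyl ethers are chosen because they can be removed at the end by buffered fluoride, without acid or hydrogenolysis at the benzylic C4–O bonds.

Step 2
Reactants: 2 7,8-bis(TBSO)-2H-chromen-2-one
Product: 4 2-ethoxy-7,8-bis(TBSO)-2H-chromene (racemic), via lactol 3 (not isolated)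
Conditions: iBu2AlH (DIBAL-H, 1.2 equiv), CH2Cl2, −78 °C; aq. potassium sodium tartrate (KNaC4H4O6); then EtOH, PPTS (5 mol %), rt
Reagents that add atoms: ethanol, CCO
Why: Partial reduction of the lactone gives the 2H-chromen-2-ol, which ionises under mild acid to the 7,8-dioxygenated benzopyrylium ion and is trapped by ethanol (lactol-to-acetal exchange); the C2 centre of 4 is erased in step 3, so its configuration is irrelevant.

Step 3
Reactants: 4 2-ethoxy-7,8-bis(TBSO)-2H-chromene; 5 [4-(TBSO)phenyl]boronic acid
Product: 7 (2S)-7,8-bis(TBSO)-2-[4-(TBSO)phenyl]-2H-chromene, via diethyl arylboronate 6 (not isolated)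
Conditions: 5, EtOH, 4 Å MS, then evaporation; 4, chiral tartaric acid monoamide (5 mol %, enantiomer that gives 2S), Yb(OTf)3 (4 mol %), EtOAc, −20 °C
Reagents that add atoms: none
Why: Enantioselective addition of an aryl boronate to a chromene acetal under combined chiral Brønsted acid/Lewis acid catalysis: the acetal ionises to the benzopyrylium ion, the boronate exchanges onto the chiral dihydroxy acid and delivers the aryl group to C2 within the resulting ion pair. This sets C2, the only stereocentre of the route fixed by a catalyst, and leaves the C3=C4 alkene ready for step 4.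

Step 4
Reactants: 7 (2S)-7,8-bis(TBSO)-2-[4-(TBSO)phenyl]-2H-chromene
Product: 8 (2R,3S,4R)-3-bromo-7,8-bis(TBSO)-2-[4-(TBSO)phenyl]chroman-4-ol (3β-Br, 4α-OH)
Conditions: NBS (1.05 equiv), THF–H2O (4:1), 0 °C, dark
Reagents that add atoms: N-bromosuccinimide, O=C1CCC(=O)N1Br; water, O
Why: Bromohydrin formation by anti addition: bromine engages C3 on the β face, away from the 2-aryl group, and water attacks the benzylic C4 (stabilised by O1 and the 7-silyloxy group) on the α face, giving the all-trans bromohydrin. C3 and C4 are thus set by substrate control from C2.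

Step 5
Reactants: 8 (2R,3S,4R)-3-bromo-7,8-bis(TBSO)-2-[4-(TBSO)phenyl]chroman-4-ol
Product: 9 (2R,3R,4R)-3,4-epoxy-7,8-bis(TBSO)-2-[4-(TBSO)phenyl]chromane (oxirane on the α face, cis to the aryl group)
Conditions: NaH (1.1 equiv), THF, 0 °C; filtration through basic Al2O3; used at once
Reagents that add atoms: none
Why: Intramolecular Williamson closure: the C4 alkoxide displaces bromide at C3 with inversion from the trans-diaxial conformer, placing the epoxide oxygen on the aryl face that direct epoxidation of 7 cannot reach. Base-only conditions and immediate use respect the acid lability of a 7-oxygenated chromene oxide.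

Step 6
Reactants: 9 (2R,3R,4R)-3,4-epoxy-7,8-bis(TBSO)-2-[4-(TBSO)phenyl]chromane (two molecules, added in two portions)
Product: 11 (2R,3S,4S)-3-{[(2R,3R,4S)-3-hydroxy-7,8-bis(TBSO)-2-[4-(TBSO)phenyl]chroman-4-yl]oxy}-7,8-bis(TBSO)-2-[4-(TBSO)phenyl]chroman-4-yl acetate, via hydroxy acetate 10 (not isolated)
Conditions: AcOH (0.55 equiv), CH2Cl2, −20 to 0 °C, first portion of 9 (0.55 equiv); then BF3·OEt2 (5 mol %), −78 °C, second portion of 9 (0.45 equiv) added over 2 h; Et3N
Reagents that add atoms: acetic acid, CC(=O)O
Why: Acid-promoted epoxide opening at the benzylic carbon, the reaction type of the acetolysis and alcoholysis of chromene and flav-3-ene oxides and of the C4 solvolyses used to join flavan units: protonation (first stage) or BF3 coordination (second stage) of the oxirane oxygen of 9 weakens the C4–O bond, whose carbon is stabilised by O1 (ortho) and the 7-silyloxy group (para), and the nucleophile enters at C4 with inversion. In the first stage acetic acid is both the acid and by far the least hindered nucleophile, so it converts its share of 9 into 10 before any alcohol competes; in the second stage the only hydroxyl able to attack is O3 of 10, because its O4 is acetylated, which fixes the C4–O–C3 regiochemistry of the ether. The step closes no ring; it forms the C4–OAc bond of the lower unit and the C4–O3 ether bond between the units, and it frees O3–H of the upper unit. Both new stereocentres (C4 of each unit) are substrate-controlled: the equatorial 2-aryl group locks ring C so that the cis C3–O bond is axial, and the nucleophile adds axially on the β face, anti to that bond (trans-diaxial opening), whether the opening is concerted or passes through the ion pair. The same conformation keeps C3–H equatorial and poorly aligned with the developing empty orbital at C4, which disfavours the hydride shift to the flavan-3-one that is typical of the trans epoxides. The selectivity the step needs is dimer over trimer: the hydroxyl of 11 that could continue the chain sits between the 2-aryl group and the newly attached flavanyl ether and is more hindered than that of 10, 10 is kept in excess over the slowly added second portion of 9, and unreacted 10 can be returned to the step. The low temperature and the catalytic amount of BF3·OEt2 are chosen so that neither the benzylic acetate of 10 nor the new benzylic ether of 11 ionises.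

Step 7
Reactants: 11 dimer mono-acetate
Product: 12 (2R,3R,4S)-3-{[(2R,3R,4S)-3-hydroxy-7,8-bis(TBSO)-2-[4-(TBSO)phenyl]chroman-4-yl]oxy}-7,8-bis(TBSO)-2-[4-(TBSO)phenyl]chroman-4-ol
Conditions: iBu2AlH (DIBAL-H, 4 equiv), CH2Cl2, −78 °C; aq. potassium sodium tartrate (KNaC4H4O6)
Reagents that add atoms: none
Why: Reductive ester cleavage at low temperature removes the acetate by attack at the acyl carbon, not by ionisation at C4, so the C4 configuration is kept. It is done while all six phenols are still silylated, so that no para-phenoxide can expel the benzylic acetate as a quinone methide.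

Step 8
Reactants: 12 hexasilylated dimer diol
Product: 13 (2R,3R,4S)-3-{[(2R,3R,4S)-3,7,8-trihydroxy-2-(4-hydroxyphenyl)chroman-4-yl]oxy}-2-(4-hydroxyphenyl)chromane-4,7,8-triol (target)
Conditions: TBAF (7 equiv), AcOH (7 equiv), THF, 0 °C, argon; Sephadex LH-20 (EtOH)
Reagents that add atoms: none
Why: Fluoride cleaves the six aryl Si–O bonds; acetic acid buffering keeps the phenols protonated, which suppresses quinone methide formation at the two para-hydroxybenzylic C4–O bonds and air oxidation of the catechols. No stereocentre is touched.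

## Compound list

1 | daphnetin (7,8-dihydroxy-2H-chromen-2-one) | O=c1ccc2ccc(O)c(O)c2o1 | starting material
2 | 7,8-bis(TBSO)-2H-chromen-2-one | O=c1ccc2ccc(O[Si](C)(C)C(C)(C)C)c(O[Si](C)(C)C(C)(C)C)c2o1 | intermediate
3 | 7,8-bis(TBSO)-2H-chromen-2-ol (lactol, racemic) | OC1C=Cc2ccc(O[Si](C)(C)C(C)(C)C)c(O[Si](C)(C)C(C)(C)C)c2O1 | intermediate (not isolated)
4 | 2-ethoxy-7,8-bis(TBSO)-2H-chromene (racemic) | CCOC1C=Cc2ccc(O[Si](C)(C)C(C)(C)C)c(O[Si](C)(C)C(C)(C)C)c2O1 | intermediate
5 | [4-(TBSO)phenyl]boronic acid | OB(O)c1ccc(O[Si](C)(C)C(C)(C)C)cc1 | starting material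
6 | diethyl [4-(TBSO)phenyl]boronate | CCOB(OCC)c1ccc(O[Si](C)(C)C(C)(C)C)cc1 | intermediate (not isolated)
7 | (2S)-7,8-bis(TBSO)-2-[4-(TBSO)phenyl]-2H-chromene | CC(C)(C)[Si](C)(C)Oc1ccc([C@H]2Oc3c(ccc(O[Si](C)(C)C(C)(C)C)c3O[Si](C)(C)C(C)(C)C)C=C2)cc1 | intermediate
8 | (2R,3S,4R)-3-bromo-7,8-bis(TBSO)-2-[4-(TBSO)phenyl]chroman-4-ol | CC(C)(C)[Si](C)(C)Oc1ccc([C@H]2Oc3c(ccc(O[Si](C)(C)C(C)(C)C)c3O[Si](C)(C)C(C)(C)C)[C@@H](O)[C@@H]2Br)cc1 | intermediate
9 | (2R,3R,4R)-3,4-epoxy-7,8-bis(TBSO)-2-[4-(TBSO)phenyl]chromane | CC(C)(C)[Si](C)(C)Oc1ccc([C@H]2Oc3c(ccc(O[Si](C)(C)C(C)(C)C)c3O[Si](C)(C)C(C)(C)C)[C@H]4O[C@@H]24)cc1 | intermediate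
10 | (2R,3S,4S)-3-hydroxy-7,8-bis(TBSO)-2-[4-(TBSO)phenyl]chroman-4-yl acetate | CC(C)(C)[Si](C)(C)Oc1ccc([C@H]2Oc3c(ccc(O[Si](C)(C)C(C)(C)C)c3O[Si](C)(C)C(C)(C)C)[C@H](OC(C)=O)[C@H]2O)cc1 | intermediate (not isolated)
11 | dimer mono-acetate: upper unit (2R,3R,4S) with free 3-OH and C4–O ether, lower unit (2R,3S,4S) with O3 ether and 4β-acetate, six aryl TBS ethers | CC(C)(C)[Si](C)(C)Oc1ccc([C@H]2Oc3c(ccc(O[Si](C)(C)C(C)(C)C)c3O[Si](C)(C)C(C)(C)C)[C@H](O[C@H]3[C@@H](c4ccc(O[Si](C)(C)C(C)(C)C)cc4)Oc4c(ccc(O[Si](C)(C)C(C)(C)C)c4O[Si](C)(C)C(C)(C)C)[C@@H]3OC(C)=O)[C@H]2O)cc1 | intermediate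
12 | hexa-O-TBS dimer diol, both units (2R,3R,4S) | CC(C)(C)[Si](C)(C)Oc1ccc([C@H]2Oc3c(ccc(O[Si](C)(C)C(C)(C)C)c3O[Si](C)(C)C(C)(C)C)[C@H](O[C@H]3[C@@H](c4ccc(O[Si](C)(C)C(C)(C)C)cc4)Oc4c(ccc(O[Si](C)(C)C(C)(C)C)c4O[Si](C)(C)C(C)(C)C)[C@@H]3O)[C@H]2O)cc1 | intermediate
13 | CNP0266687.1, (2R,3R,4S)-3-{[(2R,3R,4S)-3,7,8-trihydroxy-2-(4-hydroxyphenyl)chroman-4-yl]oxy}-2-(4-hydroxyphenyl)chromane-4,7,8-triol | Oc1ccc([C@H]2Oc3c(ccc(O)c3O)[C@H](O[C@H]3[C@@H](c4ccc(O)cc4)Oc4c(ccc(O)c4O)[C@@H]3O)[C@H]2O)cc1 | target

## Step count and least certain steps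

Total step count: 8. Longest linear sequence: 8 steps (1 to 13); 5 is purchased.

**Step 6 (key step).** The most likely failure is chain growth beyond the dimer: the hydroxyl of 11 opens a further molecule of 9, and the less 10 remains, the more this counts. Slow capture by the hindered O3 of 10 would also give the activated epoxide time to rearrange or to be attacked by the oxirane oxygen of another molecule of 9. The fallback sets out from 9 and comes back at 11, with two different, isolated partners and a thiophilic promoter:
- One portion of 9 is opened with benzyl mercaptan (PPTS cat., CH2Cl2, −20 °C) to the 4β-benzylsulfanyl alcohol F1.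
- A second portion is acetolysed in an acetic acid-rich medium and 10 is isolated.
- F1 is ionised with AgBF4 (THF, 0 °C, 2,6-di-tert-butylpyridine) in the presence of a threefold excess of 10 to give 11. The promoter does not touch the acetate of 10, and the excess of 10 outcompetes attack by the free O3 of F1.

**Step 3.** Enantiofacial discrimination may be insufficient because the very electron-rich benzopyrylium ion can react through an uncatalysed background pathway; the product can also racemise by electrocyclic ring opening if warmed. The fallback sets out from 5 and comes back at 7 through an asymmetric conjugate addition: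
- Commercial 2',3',4'-trihydroxyacetophenone is condensed with DMF dimethyl acetal and cyclised with aqueous HCl to 7,8-dihydroxy-4H-chromen-4-one F2.
- Silylation (TBSCl, imidazole) gives the bis(silyl ether) F3.
- Addition of 5 (Pd(OCOCF3)2, t-BuPyOx ligand of the appropriate hand, NH4PF6, H2O, ClCH2CH2Cl, 60 °C) gives the (2S)-flavanone F4.
- NaBH4 (MeOH/THF, 0 °C) gives the (2S,4S)-flavan-4-ol F5, and dehydration with the Burgess reagent (toluene, 50 °C) gives 7.

**Step 4.** Electrophilic bromination of ring A at C6 (para to O1, ortho to O7) may compete with bromonium formation, and water may be captured on both faces of the benzylic cation. The fallback sets out from 7 and comes back at 11 without electrophilic halogen: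
- BH3·THF then NaBO3·4H2O gives the 2,3-trans flavan-3-ol F6 (borane anti to the aryl group).
- Dess–Martin periodinane gives the flavan-3-one F7.
- LiBH(s-Bu)3 with LiBr at −78 °C gives the 2,3-cis flavan-3-ol F8 (hydride anti to the aryl group).
- DDQ in CH2Cl2 containing acetic acid functionalises C4 of F8 trans to O3 and gives 10.
- DDQ oxidation of a second portion of F8 in the presence of excess 10 gives 11.

**Step 5.** The epoxide may be lost during isolation through acid-catalysed ring opening or rearrangement on glass or adsorbent, and the alkoxide may abstract a silyl group from an aryl ether before it closes the ring. The fallback sets out from 8 and comes back at 11 without a discrete epoxide and makes no new compound (F0):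
- AgOAc in AcOH/CH2Cl2 removes bromide from C3 with participation of the trans C4 oxygen and gives 10 directly.
- A second portion of 8 is then activated with AgOTf and 2,6-di-tert-butylpyridine in the presence of excess 10 to give 11.

## Further compounds

F1 | step 6 | (2R,3S,4S)-4-(benzylsulfanyl)-7,8-bis(TBSO)-2-[4-(TBSO)phenyl]chroman-3-ol | CC(C)(C)[Si](C)(C)Oc1ccc([C@H]2Oc3c(ccc(O[Si](C)(C)C(C)(C)C)c3O[Si](C)(C)C(C)(C)C)[C@H](SCc3ccccc3)[C@H]2O)cc1
F2 | step 3 | 7,8-dihydroxy-4H-chromen-4-one | O=c1ccoc2c(O)c(O)ccc12
F3 | step 3 | 7,8-bis(TBSO)-4H-chromen-4-one | O=c1ccoc2c(O[Si](C)(C)C(C)(C)C)c(O[Si](C)(C)C(C)(C)C)ccc12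
F4 | step 3 | (2S)-7,8-bis(TBSO)-2-[4-(TBSO)phenyl]chroman-4-one | O=C1C[C@@H](c2ccc(O[Si](C)(C)C(C)(C)C)cc2)Oc2c(O[Si](C)(C)C(C)(C)C)c(O[Si](C)(C)C(C)(C)C)ccc12
F5 | step 3 | (2S,4S)-7,8-bis(TBSO)-2-[4-(TBSO)phenyl]chroman-4-ol | O[C@H]1C[C@@H](c2ccc(O[Si](C)(C)C(C)(C)C)cc2)Oc2c(O[Si](C)(C)C(C)(C)C)c(O[Si](C)(C)C(C)(C)C)ccc12
F6 | step 4 | (2R,3S)-7,8-bis(TBSO)-2-[4-(TBSO)phenyl]chroman-3-ol | CC(C)(C)[Si](C)(C)Oc1ccc([C@H]2Oc3c(ccc(O[Si](C)(C)C(C)(C)C)c3O[Si](C)(C)C(C)(C)C)C[C@@H]2O)cc1
F7 | step 4 | (2R)-7,8-bis(TBSO)-2-[4-(TBSO)phenyl]chroman-3-one | CC(C)(C)[Si](C)(C)Oc1ccc([C@H]2Oc3c(ccc(O[Si](C)(C)C(C)(C)C)c3O[Si](C)(C)C(C)(C)C)CC2=O)cc1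
F8 | step 4 | (2R,3R)-7,8-bis(TBSO)-2-[4-(TBSO)phenyl]chroman-3-ol | CC(C)(C)[Si](C)(C)Oc1ccc([C@H]2Oc3c(ccc(O[Si](C)(C)C(C)(C)C)c3O[Si](C)(C)C(C)(C)C)C[C@H]2O)cc1
F0 | step 5 | none | none
A1 | alternative 1 | (2R,3S,4S)-4-(benzylsulfanyl)-7,8-bis(benzyloxy)-2-[4-(benzyloxy)phenyl]chroman-3-ol | C(c1ccccc1)Oc1ccc([C@H]2Oc3c(ccc(OCc4ccccc4)c3OCc3ccccc3)[C@H](SCc3ccccc3)[C@H]2O)cc1
A2 | alternative 1 | (2R,3R,4S)-4-(allyloxy)-7,8-bis(benzyloxy)-2-[4-(benzyloxy)phenyl]chroman-3-ol | C(c1ccccc1)Oc1ccc([C@H]2Oc3c(ccc(OCc4ccccc4)c3OCc3ccccc3)[C@H](OCC=C)[C@H]2O)cc1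
A3 | alternative 2 | (2R,3R,4S)-3,7,8-tris(TBSO)-2-[4-(TBSO)phenyl]chroman-4-ol | CC(C)(C)[Si](C)(C)Oc1ccc([C@H]2Oc3c(ccc(O[Si](C)(C)C(C)(C)C)c3O[Si](C)(C)C(C)(C)C)[C@H](O)[C@H]2O[Si](C)(C)C(C)(C)C)cc1
A4 | alternative 2 | (2R)-2-[2,3-bis(TBSO)-6-vinylphenoxy]-2-[4-(TBSO)phenyl]acetic acid | OC(=O)[C@@H](c1ccc(O[Si](C)(C)C(C)(C)C)cc1)Oc1c(C=C)ccc(O[Si](C)(C)C(C)(C)C)c1O[Si](C)(C)C(C)(C)C
A5 | alternative 2 | ester of A3 (through O4) with A4 | CC(C)(C)[Si](C)(C)Oc1ccc([C@H]2Oc3c(ccc(O[Si](C)(C)C(C)(C)C)c3O[Si](C)(C)C(C)(C)C)[C@H](OC(=O)[C@@H](c3ccc(O[Si](C)(C)C(C)(C)C)cc3)Oc3c(C=C)ccc(O[Si](C)(C)C(C)(C)C)c3O[Si](C)(C)C(C)(C)C)[C@H]2O[Si](C)(C)C(C)(C)C)cc1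
A6 | alternative 2 | cyclic enol ether: O4 of A3 bonded to C3 of (2R)-7,8-bis(TBSO)-2-[4-(TBSO)phenyl]-2H-chromene | CC(C)(C)[Si](C)(C)Oc1ccc([C@H]2Oc3c(ccc(O[Si](C)(C)C(C)(C)C)c3O[Si](C)(C)C(C)(C)C)[C@H](OC3=Cc4ccc(O[Si](C)(C)C(C)(C)C)c(O[Si](C)(C)C(C)(C)C)c4O[C@@H]3c3ccc(O[Si](C)(C)C(C)(C)C)cc3)[C@H]2O[Si](C)(C)C(C)(C)C)cc1
A7 | alternative 3 | 2-hydroxy-3,4-bis(TBSO)benzaldehyde | O=Cc1ccc(O[Si](C)(C)C(C)(C)C)c(O[Si](C)(C)C(C)(C)C)c1O
A8 | alternative 3 | (Z)-2-[4-(TBSO)phenyl]ethenyl acetate | CC(=O)O/C=C\c1ccc(O[Si](C)(C)C(C)(C)C)cc1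
A9 | alternative 3 | 3-O-acetate of 11 (upper unit 3-acetate, lower unit 4-acetate) | CC(C)(C)[Si](C)(C)Oc1ccc([C@H]2Oc3c(ccc(O[Si](C)(C)C(C)(C)C)c3O[Si](C)(C)C(C)(C)C)[C@H](O[C@H]3[C@@H](c4ccc(O[Si](C)(C)C(C)(C)C)cc4)Oc4c(ccc(O[Si](C)(C)C(C)(C)C)c4O[Si](C)(C)C(C)(C)C)[C@@H]3OC(C)=O)[C@H]2OC(C)=O)cc1
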